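**Strategy**

Everything rests on the bond between C3 of the chromen-4-one and C1′ of the 2,4,5-trimethoxyphenyl ring, which is made as plants are presumed to make it: by a 1,2-aryl shift. The precursor is a 2′-hydroxychalcone in which that ring still sits on the future C2. Thallium(III) nitrate in methanol moves it to the future C3, and acid then closes the pyranone ring in the same operation. The step exploits the C2–C3 enone of the C6–C3–C6 chain and the migratory aptitude of the B ring, whose 2′- and 4′-methoxy groups stabilise the bridged cation. The 8-methoxy group is set beforehand; the 6-prenyl group follows by Claisen rearrangement onto C6, the only free ring-A carbon.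

Key step: step 4

Remarks on the chemistry: (i) the target has no stereocentre and no stereogenic double bond, so no stereocontrol is required; the stereocentres of intermediates 6 and 11 form as racemates and vanish within the same step. (ii) Ketone 1, aldehyde 4 and carbonate 9 are taken as catalogue compounds.

**Route**

Step 1
Reactants: 1 1-[2,4-bis(benzyloxy)-6-hydroxyphenyl]ethan-1-one
Product: 2 1-[4,6-bis(benzyloxy)-3-bromo-2-hydroxyphenyl]ethan-1-one
Conditions: NBS (1.0 equiv), CH2Cl2, 0 °C to rt, dark
Reagents that add atoms: N-bromosuccinimide, O=C1CCC(=O)N1Br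
Why: Electrophilic aromatic bromination of a phloroglucinol-type ring; the carbonyl-chelated free OH should direct to its ortho carbon C3, while C5 is shielded by two flanking benzyloxy groups, and one equivalent of NBS should hold the reaction at mono-bromination.

Step 2
Reactants: 2 1-[4,6-bis(benzyloxy)-3-bromo-2-hydroxyphenyl]ethan-1-one
Product: 3 1-[4,6-bis(benzyloxy)-2-hydroxy-3-methoxyphenyl]ethan-1-one
Conditions: NaOMe (5 equiv), CuBr (0.2 equiv), EtOAc (cat.), MeOH/DMF, 100 °C, sealed tube, argon
Reagents that add atoms: sodium methoxide, [Na+].[O-]C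
Why: Copper-catalysed Ullmann-type methanolysis of an aryl bromide that sits ortho to a phenoxide, the arrangement in which this exchange is known to run well; benzyl ethers are inert to methoxide and the di-ortho-substituted ketone is a poor aldol partner.

Step 3
Reactants: 3 1-[4,6-bis(benzyloxy)-2-hydroxy-3-methoxyphenyl]ethan-1-one; 4 2,4,5-trimethoxybenzaldehyde
Product: 5 (E)-1-[4,6-bis(benzyloxy)-2-hydroxy-3-methoxyphenyl]-3-(2,4,5-trimethoxyphenyl)prop-2-en-1-one
Conditions: KOH (50% aq), EtOH, rt, 48 h; then dilute HCl to pH 5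
Reagents that add atoms: none
Why: Claisen–Schmidt aldol condensation with an aldehyde that has no α-hydrogen; E1cB dehydration should give the thermodynamically favoured E-enone, and in strong base the phenoxide keeps the product as the open chalcone instead of the flavanone.

Step 4
Reactants: 5 (E)-1-[4,6-bis(benzyloxy)-2-hydroxy-3-methoxyphenyl]-3-(2,4,5-trimethoxyphenyl)prop-2-en-1-one
Product: 7 5,7-bis(benzyloxy)-8-methoxy-3-(2,4,5-trimethoxyphenyl)-4H-chromen-4-one, via β-ketoacetal 6 (not isolated)
Conditions: Tl(NO3)3·3H2O (1.2 equiv), MeOH/CH(OMe)3 (3:1), rt, dark; filter off TlNO3; then 10% aq HCl, MeOH, 50 °C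
Reagents that add atoms: methanol, CO (two molecules enter intermediate 6 as its acetal methoxy groups and leave again on ring closure; none of their atoms stays in 7)
Why: Tl(III) adds as an electrophile to Cα of the enone while methanol adds to the benzylic Cβ (oxythallation); heterolysis of the weak C–Tl bond, with thallium leaving as Tl(I), is assisted by the 2,4,5-trimethoxyphenyl ring, which bridges as a phenonium ion and ends on Cα, and the oxocarbenium ion left at Cβ is trapped by methanol as dimethyl acetal 6. The closest known reaction type is the thallium(III) nitrate oxidative rearrangement of 2′-hydroxychalcones to isoflavones, the laboratory counterpart of the enzymatic 2→3 aryl shift of flavanones. On acidification the acetal ionises and the free phenol oxygen closes the pyranone ring by 6-exo-trig attack on the oxocarbenium carbon, after which loss of the second methanol gives the C2=C3 double bond. No stereocentre remains: the one at C2 of 6 forms as a racemate and is erased by the elimination. The step needs aryl migration to outrun attack of the phenol oxygen (aurone formation) and plain dehydrogenation, which the ortho- and para-methoxy groups of the migrating ring should secure. It also needs ring closure through the oxygen next to the methoxy-bearing carbon, which is secured because the other ortho oxygen is a benzyl ether that survives dilute acid.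

Step 5
Reactants: 7 5,7-bis(benzyloxy)-8-methoxy-3-(2,4,5-trimethoxyphenyl)-4H-chromen-4-one
Product: 8 isocaviunin [5,7-dihydroxy-8-methoxy-3-(2,4,5-trimethoxyphenyl)-4H-chromen-4-one]
Conditions: H2 (1 atm), 10% Pd/C, EtOAc/MeOH (1:1), rt; stop after uptake of 2 equiv
Reagents that add atoms: none
Why: Hydrogenolysis of aryl benzyl ethers over palladium; the methyl ethers are inert and the chromone C2=C3 bond should survive at 1 atm and rt if the reaction is stopped at two equivalents.

Step 6
Reactants: 8 isocaviunin; 9 tert-butyl 2-methylbut-3-en-2-yl carbonate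
Product: 10 5-hydroxy-8-methoxy-7-[(2-methylbut-3-en-2-yl)oxy]-3-(2,4,5-trimethoxyphenyl)-4H-chromen-4-one
Conditions: Pd(PPh3)4 (5 mol %), 9 (1.5 equiv), THF, 0 °C
Reagents that add atoms: none
Why: Tsuji–Trost O-allylation; Pd(0) ionises the tertiary allylic carbonate with loss of CO2, the tert-butoxide released deprotonates only the acidic 7-OH (the 5-OH is held in a hydrogen bond to C4=O), and the phenoxide should attack the more substituted terminus of the 1,1-dimethylallyl–Pd complex under kinetic control at 0 °C to give the branched ether.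

Step 7
Reactants: 10 5-hydroxy-8-methoxy-7-[(2-methylbut-3-en-2-yl)oxy]-3-(2,4,5-trimethoxyphenyl)-4H-chromen-4-one
Product: 12 6-prenylisocaviunin [5,7-dihydroxy-8-methoxy-6-(3-methylbut-2-en-1-yl)-3-(2,4,5-trimethoxyphenyl)-4H-chromen-4-one], via cyclohexadienone 11 (not isolated)
Conditions: N,N-diethylaniline, 120 °C, argon
Reagents that add atoms: none
Why: Aromatic ortho-Claisen rearrangement ([3,3]-sigmatropic shift); C8 carries OMe, so a shift there would give a dienone that cannot tautomerise and reverts, and the allyl unit should arrive with allylic inversion at C6 as the linear prenyl group, after which dienone 11 tautomerises to the phenol; the basic solvent suppresses acid-catalysed chroman formation.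

**Compound list**

1 | 1-[2,4-bis(benzyloxy)-6-hydroxyphenyl]ethan-1-one | CC(=O)c1c(O)cc(OCc2ccccc2)cc1OCc1ccccc1 | starting material
2 | 1-[4,6-bis(benzyloxy)-3-bromo-2-hydroxyphenyl]ethan-1-one | CC(=O)c1c(O)c(Br)c(OCc2ccccc2)cc1OCc1ccccc1 | intermediate
3 | 1-[4,6-bis(benzyloxy)-2-hydroxy-3-methoxyphenyl]ethan-1-one | CC(=O)c1c(O)c(OC)c(OCc2ccccc2)cc1OCc1ccccc1 | intermediate
4 | 2,4,5-trimethoxybenzaldehyde | COc1cc(OC)c(C=O)cc1OC | starting material
5 | (E)-1-[4,6-bis(benzyloxy)-2-hydroxy-3-methoxyphenyl]-3-(2,4,5-trimethoxyphenyl)prop-2-en-1-one | COc1cc(OC)c(/C=C/C(=O)c2c(O)c(OC)c(OCc3ccccc3)cc2OCc2ccccc2)cc1OC | intermediate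
6 | 1-[4,6-bis(benzyloxy)-2-hydroxy-3-methoxyphenyl]-3,3-dimethoxy-2-(2,4,5-trimethoxyphenyl)propan-1-one (racemic, not isolated) | COc1cc(OC)c(C(C(OC)OC)C(=O)c2c(O)c(OC)c(OCc3ccccc3)cc2OCc2ccccc2)cc1OC | intermediate
7 | 5,7-bis(benzyloxy)-8-methoxy-3-(2,4,5-trimethoxyphenyl)-4H-chromen-4-one | COc1cc(OC)c(-c2coc3c(OC)c(OCc4ccccc4)cc(OCc4ccccc4)c3c2=O)cc1OC | intermediate
8 | isocaviunin, 5,7-dihydroxy-8-methoxy-3-(2,4,5-trimethoxyphenyl)-4H-chromen-4-one | COc1cc(OC)c(-c2coc3c(OC)c(O)cc(O)c3c2=O)cc1OC | intermediate
9 | tert-butyl 2-methylbut-3-en-2-yl carbonate | C=CC(C)(C)OC(=O)OC(C)(C)C | starting material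
10 | 5-hydroxy-8-methoxy-7-[(2-methylbut-3-en-2-yl)oxy]-3-(2,4,5-trimethoxyphenyl)-4H-chromen-4-one | COc1cc(OC)c(-c2coc3c(OC)c(OC(C)(C)C=C)cc(O)c3c2=O)cc1OC | intermediate
11 | 5-hydroxy-8-methoxy-6-(3-methylbut-2-en-1-yl)-3-(2,4,5-trimethoxyphenyl)-4H-chromene-4,7(6H)-dione (racemic dienone tautomer, not isolated) | COc1cc(OC)c(C2=COC3=C(OC)C(=O)C(CC=C(C)C)C(O)=C3C2=O)cc1OC | intermediate
12 | 6-prenylisocaviunin, 5,7-dihydroxy-8-methoxy-6-(3-methylbut-2-en-1-yl)-3-(2,4,5-trimethoxyphenyl)-4H-chromen-4-one | COc1cc(OC)c(-c2coc3c(OC)c(O)c(CC=C(C)C)c(O)c3c2=O)cc1OC | target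

**Step count and risks**

Total step count: 7. Longest linear sequence: 7 steps (1 to 12).

Steps most likely to fail:

1. Step 4 (key step). Thallium(III) may oxidise the two electron-rich rings (oxidative dealkylation towards quinones), or the phenol oxygen may attack before the aryl group migrates, which leads to aurone-type ring closure. The fallback makes the same bond by cross-coupling and sets out from ketone 3. Heating 3 with N,N-dimethylformamide dimethyl acetal (toluene, 90 °C) should give the enaminone (E)-1-[4,6-bis(benzyloxy)-2-hydroxy-3-methoxyphenyl]-3-(dimethylamino)prop-2-en-1-one F1. Iodine (2 equiv, MeOH, rt) should iodinate its α-carbon and close the ring to 5,7-bis(benzyloxy)-3-iodo-8-methoxy-4H-chromen-4-one F2. Suzuki–Miyaura coupling of F2 with commercial (2,4,5-trimethoxyphenyl)boronic acid (COc1cc(OC)c(B(O)O)cc1OC; Pd(dppf)Cl2, aq Na2CO3, DME, 80 °C) comes back to the route at 7.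

2. Step 2. The hindered, electron-rich bromide may exchange slowly, so that reductive loss of bromine or base-induced condensation of the methyl ketone competes. The fallback brings the oxygen in by Dakin oxidation and sets out from 1, which also makes step 1 unnecessary. Magnesium-mediated ortho-formylation (MgCl2, Et3N, paraformaldehyde, MeCN, reflux) should give 3-acetyl-4,6-bis(benzyloxy)-2-hydroxybenzaldehyde F3, formylated only next to the free OH. Dakin oxidation (H2O2, aq NaOH, THF, 0 °C, argon) should give the catechol 1-[4,6-bis(benzyloxy)-2,3-dihydroxyphenyl]ethan-1-one F4. Methylation of its non-chelated 3-OH (MeI 1.05 equiv, K2CO3, acetone, rt) comes back to the route at 3.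

3. Step 6. The phenoxide, flanked by the 8-methoxy group, may attack the less substituted allyl terminus (linear prenyl ether, which would give the wrong Claisen product) or react through carbon. The fallback builds the tertiary ether by copper-catalysed propargylation and sets out from 8. Treatment with 3-chloro-3-methylbut-1-yne (C#CC(C)(C)Cl; K2CO3, KI, CuI cat., acetone, reflux) should give 5-hydroxy-8-methoxy-7-[(2-methylbut-3-yn-2-yl)oxy]-3-(2,4,5-trimethoxyphenyl)-4H-chromen-4-one F5. Semi-hydrogenation over Lindlar catalyst (H2 1 atm, quinoline, EtOAc, rt) comes back to the route at 10.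

**Further compounds**

F1 | step 4 | (E)-1-[4,6-bis(benzyloxy)-2-hydroxy-3-methoxyphenyl]-3-(dimethylamino)prop-2-en-1-one | CN(C)/C=C/C(=O)c1c(O)c(OC)c(OCc2ccccc2)cc1OCc1ccccc1
F2 | step 4 | 5,7-bis(benzyloxy)-3-iodo-8-methoxy-4H-chromen-4-one | COc1c(OCc2ccccc2)cc(OCc2ccccc2)c2c(=O)c(I)coc12
F3 | step 2 | 3-acetyl-4,6-bis(benzyloxy)-2-hydroxybenzaldehyde | CC(=O)c1c(O)c(C=O)c(OCc2ccccc2)cc1OCc1ccccc1
F4 | step 2 | 1-[4,6-bis(benzyloxy)-2,3-dihydroxyphenyl]ethan-1-one | CC(=O)c1c(O)c(O)c(OCc2ccccc2)cc1OCc1ccccc1
F5 | step 6 | 5-hydroxy-8-methoxy-7-[(2-methylbut-3-yn-2-yl)oxy]-3-(2,4,5-trimethoxyphenyl)-4H-chromen-4-one | COc1cc(OC)c(-c2coc3c(OC)c(OC(C)(C)C#C)cc(O)c3c2=O)cc1OC
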